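Take the logarithm first.

| setting | north-east | north-west | south-west | south |
|---|---|---|---|---|
| starting material | 0.400 M | 0.400 M | 0.800 M | 1.40 M |
| target |  | 0.120 M |  |  |
| time |  |  |  | 49 min |

| run | time / min | [target] / M |
|---|---|---|
| north-east run | 9.8 | 0.104 |
| north-east run | 20 | 0.185 |
| north-east run | 29 | 0.224 |
| north-east run | 39 | 0.271 |
| north-east run | 49 | 0.310 |
| north-west run | 9.8 | 0.218 |
| north-west run | 20 | 0.298 |
| north-west run | 29 | 0.351 |
| north-west run | 39 | 0.403 |
| north-west run | 49 | 0.432 |
| south-west run | 9.8 | 0.197 |
| south-west run | 20 | 0.362 |
| south-west run | 29 | 0.462 |
| south-west run | 39 | 0.554 |
| south-west run | 49 | 0.620 |

(scatter of a reading: 0.004 M)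

- Overall: starting material -> target.
- Constant volume, constant temperature.
- The analysis sees a species whether free or bound.
- An order is taken over about fifteen percent of the charge, up and down.

- how the opening rate goes with [starting material] round the charge of the north-east run: the exponent of the rate at two percent of starting material gone to target (one fixed amount of target, the same in the runs compared)
- target in the south run at 49 min, as a share of the starting material charged

What do you read from a decay curve? The remaining [starting material], which is the charge minus the target made, on a logarithmic scale. The north-east run, with 0.310 M of target at 49 min, gives 75.6 min. That is the decade time, the time in which [starting material] falls by a factor of 10. As a time constant it is 32.8 min.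

Does it change with the charge? The south-west run, on 2.00 times the charge, reads 75.6 min. In first-order decay the decade time does not depend on the charge, and these two readings agree.

And with target present? Taking the added 0.120 M off the last north-west reading gives 74.5 min, and the scatter of one reading moves such a figure by 2.25 min.

So is the order exactly one? That is not shown. The first readings of the south-west and north-east runs, taken at one time, give an exponent of 0.922, with a scatter of 0.0627. That spans a doubling of the charge and is taken at one time, not at one amount of target, but it is the figure I commit to.

And the south run? Its charge lies beyond the runs, at 1.75 times the south-west charge. Carrying the decade time over, I expect a share of 77.5% at 49 min.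

The forecast gives an exponent of 1 and a share of 77.4%, on the ground that “Doubling the charge doubles the rate, with the same k”. The two shares differ by 0.1 percentage points.

The south run gives 77.3% at 49 min, and the opening exponent is 0.90.

    2 starting material ⇌ intermediate + starting material (0.2628 M⁻¹ min⁻¹, 0.06660 M⁻¹ min⁻¹)
    intermediate → target (2.382 min⁻¹)
    2 starting material ⇌ idle substrate dimer, settled at all times (4.050 M⁻¹)
    starting material → target (0.02712 min⁻¹)

Where the same amount of target has been made, the south-west run goes 1.8 times as fast as the north-east run. For the north-west run, the decade time times the logarithm of 2 reckons 22.8 min for the target made to reach half of the charge, and that run shows 23.4 min.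

The numbers in the tables stem from a simulated flask for an exercise; the scatter is artificial.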